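**Retrosynthetic overview**
1. The last bond made is the C(acyl)–CH2 bond of the dodecanoyl chain, by rhodium-catalysed hydroacylation of 1-undecene (13) with the unprotected aldehyde 12. This adds eleven of the thirty-three carbons, forms no by-product and gives the target directly.
2. Enabling feature: on ring D (the phloroglucinol ring on C4) the acyl-bearing carbon sits between two phenolic OH groups. At the aldehyde oxidation level this is a salicylaldehyde, whose ortho phenoxide O and formyl C–H close a five-membered acyl–rhodium chelate.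
3. Aldehyde 12 comes from ring-D-selective formylation of pentaphenol 10. Compound 10 comes from flav-3-ene 8 by hydrogenation of C3=C4 anti to the C2 aryl group (sets 4S, 2,4-cis) with loss of all benzyl groups.
4. Flavene 8 comes from Negishi coupling at C4 of enol triflate 3 with the arylzinc made from bromide 5. Triflate 3 derives from chiral-pool (2S)-liquiritigenin 1, which supplies C2.
5. Ring order: no ring is built. Rings A, C and B arrive together in 1 and ring D arrives as a preformed benzene.

Key step: step 7

Assumption: (2S)-liquiritigenin is taken as the commercial, enantiopure natural enantiomer; slow rotation about the C4–ring D bond is not a stereo element of the target as drawn, so rotamers are treated as one compound.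

**Step 1**
Reactants: 1 (2S)-liquiritigenin [(2S)-7-hydroxy-2-(4-hydroxyphenyl)chroman-4-one]
Product: 2 (2S)-7-(benzyloxy)-2-[4-(benzyloxy)phenyl]chroman-4-one
Conditions: BnOH (2.5 equiv), PPh3 (2.5 equiv), DIAD (2.5 equiv), THF, 0 °C to rt
Reagents that add atoms: benzyl alcohol, OCc1ccccc1
Why: Mitsunobu etherification of the two phenols runs under essentially neutral conditions, so the base-triggered retro-oxa-Michael opening of the flavanone that would racemise C2 is avoided and the 2S centre is carried through unchanged.

**Step 2**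
Reactants: 2 (2S)-7-(benzyloxy)-2-[4-(benzyloxy)phenyl]chroman-4-one
Product: 3 (2S)-7-(benzyloxy)-2-[4-(benzyloxy)phenyl]-2H-chromen-4-yl trifluoromethanesulfonate
Conditions: Tf2O (1.2 equiv), 2,6-di-tert-butyl-4-methylpyridine (1.5 equiv), CH2Cl2, 0 °C to rt
Reagents that add atoms: trifluoromethanesulfonic anhydride, O=S(=O)(OS(=O)(=O)C(F)(F)F)C(F)(F)F
Why: Enol triflate formation by O-sulfonylation of the electron-rich aryl ketone and loss of a C3 proton to the hindered pyridine never passes through a free enolate, so the E1cB ring-opening channel stays closed and C2 is not touched.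

**Step 3**
Reactants: 4 1,3,5-tris(benzyloxy)benzene
Product: 5 2-bromo-1,3,5-tris(benzyloxy)benzene
Conditions: NBS (1.0 equiv), CH2Cl2, -40 °C to 0 °C
Reagents that add atoms: N-bromosuccinimide, O=C1CCC(=O)N1Br
Why: Electrophilic aromatic bromination of the symmetric trialkoxybenzene, whose three free positions are equivalent, should stop at the monobromide with one equivalent of NBS at low temperature.

**Step 4**
Reactants: 5 2-bromo-1,3,5-tris(benzyloxy)benzene; 3 (2S)-7-(benzyloxy)-2-[4-(benzyloxy)phenyl]-2H-chromen-4-yl trifluoromethanesulfonate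
Product: 8 (2S)-7-(benzyloxy)-2-[4-(benzyloxy)phenyl]-4-[2,4,6-tris(benzyloxy)phenyl]-2H-chromene, via aryllithium 6 (not isolated), via arylzinc chloride 7 (not isolated)
Conditions: 5, n-BuLi, THF, -78 °C; ZnCl2, -78 °C to rt; then 3, Pd2(dba)3 (2 mol %), XPhos (8 mol %), THF, 55 °C, dark
Reagents that add atoms: none
Why: Bromine–lithium exchange and transmetalation give a non-basic arylzinc that should couple with the alkenyl triflate in a Negishi reaction under a zerovalent palladium/bulky biarylphosphine catalyst suited to doubly ortho-substituted nucleophiles, while the sp3 centre C2 is not involved and keeps its configuration as long as heat and light, which could open the 2H-chromene electrocyclically, are limited.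

**Step 5**
Reactants: 8 (2S)-7-(benzyloxy)-2-[4-(benzyloxy)phenyl]-4-[2,4,6-tris(benzyloxy)phenyl]-2H-chromene
Product: 10 2-[(2S,4S)-7-hydroxy-2-(4-hydroxyphenyl)chroman-4-yl]benzene-1,3,5-triol, via pentabenzyl cis-flavan 9 (not isolated)
Conditions: H2 (3 atm), 10% Pd/C, EtOAc, rt; then MeOH, Pd(OH)2/C, H2 (1 atm), rt
Reagents that add atoms: none
Why: Heterogeneous syn-hydrogenation should add hydrogen to the face of C3=C4 opposite the neighbouring C2 aryl group, placing H-4 cis to H-2 and so the ring D aryl cis to the ring B aryl (4S, substrate control by C2), after which hydrogenolysis cleaves the five aryl benzyl ethers while the flavan C2–O bond, no longer allylic, is expected to survive (if some O-debenzylation runs ahead of saturation, the same product results).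

**Step 6**
Reactants: 10 2-[(2S,4S)-7-hydroxy-2-(4-hydroxyphenyl)chroman-4-yl]benzene-1,3,5-triol
Product: 12 2,4,6-trihydroxy-3-[(2S,4S)-7-hydroxy-2-(4-hydroxyphenyl)chroman-4-yl]benzaldehyde, via aryl iminium chloride 11 (not isolated)
Conditions: POCl3 (1.1 equiv), DMF (1.5 equiv), MeCN, -15 °C to rt; then H2O, 40 °C
Reagents that add atoms: N,N-dimethylformamide, CN(C)C=O; water, O
Why: Vilsmeier–Haack formylation should attack the most nucleophilic ring, the triply oxygenated ring D, whose two free positions are constitutionally equivalent and which the new formyl group deactivates against a second attack, while the doubly oxygenated ring A reacts more slowly and ring B not at all at low temperature.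

**Step 7**
Reactants: 12 2,4,6-trihydroxy-3-[(2S,4S)-7-hydroxy-2-(4-hydroxyphenyl)chroman-4-yl]benzaldehyde; 13 1-undecene
Product: 14 1-{2,4,6-trihydroxy-3-[(2S,4S)-7-hydroxy-2-(4-hydroxyphenyl)chroman-4-yl]phenyl}dodecan-1-one
Conditions: [Rh(cod)OMe]2 (2.5 mol %), racemic BINOL-derived N,N-diisopropylphosphoramidite (6 mol %), K3PO4 (10 mol %), 13 (4 equiv), THF, 70 °C, Ar
Reagents that add atoms: none
Why: K3PO4 removes the most acidic proton of 12, that of a ring D hydroxyl flanking the formyl group (a vinylogous carboxylic acid), and the phenoxide binds monovalent rhodium so that the formyl C–H adds oxidatively to give a five-membered acyl rhodium hydride chelate (Rh, phenoxide O, two ring D carbons, acyl C) in which trivalent rhodium is held back from decarbonylation. 1-Undecene then coordinates, the hydride migrates to its internal carbon (anti-Markovnikov hydrometalation, favoured by the bulky monodentate phosphoramidite), and reductive elimination joins the acyl carbon to the terminal CH2, which becomes the alpha-methylene of the dodecanoyl chain. The closest known reaction type is the rhodium/phosphoramidite-catalysed intermolecular hydroacylation of unactivated terminal alkenes with salicylaldehydes, which gives linear 2-hydroxyaryl alkyl ketones. No ring is closed and no stereocentre is created, and C2 and C4 should stay intact because the medium is neutral to weakly basic, the base is substoichiometric and no acid is present that could ionise the benzylic positions. The step needs linear over branched regioselectivity, secured by the unbiased terminal alkene and the ligand, and chemoselectivity among five phenols and three electron-rich rings, secured because only the ring D hydroxyls ortho to the formyl group can close the chelate. Because the reaction is a pure addition that tolerates free phenols, it should deliver the target with no protecting group left to remove.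

**Compound list**
1 | (2S)-liquiritigenin, (2S)-7-hydroxy-2-(4-hydroxyphenyl)chroman-4-one | O=C1C[C@@H](c2ccc(O)cc2)Oc2cc(O)ccc21 | starting material
2 | (2S)-7-(benzyloxy)-2-[4-(benzyloxy)phenyl]chroman-4-one | O=C1C[C@@H](c2ccc(OCc3ccccc3)cc2)Oc2cc(OCc3ccccc3)ccc21 | intermediate
3 | (2S)-7-(benzyloxy)-2-[4-(benzyloxy)phenyl]-2H-chromen-4-yl trifluoromethanesulfonate | O=S(=O)(OC1=C[C@@H](c2ccc(OCc3ccccc3)cc2)Oc2cc(OCc3ccccc3)ccc21)C(F)(F)F | intermediate
4 | 1,3,5-tris(benzyloxy)benzene | c1ccc(COc2cc(OCc3ccccc3)cc(OCc3ccccc3)c2)cc1 | starting material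
5 | 2-bromo-1,3,5-tris(benzyloxy)benzene | Brc1c(OCc2ccccc2)cc(OCc2ccccc2)cc1OCc1ccccc1 | intermediate
6 | [2,4,6-tris(benzyloxy)phenyl]lithium (formed in the flask) | [Li]c1c(OCc2ccccc2)cc(OCc2ccccc2)cc1OCc1ccccc1 | intermediate
7 | chloro[2,4,6-tris(benzyloxy)phenyl]zinc (formed in the flask) | Cl[Zn]c1c(OCc2ccccc2)cc(OCc2ccccc2)cc1OCc1ccccc1 | intermediate
8 | (2S)-7-(benzyloxy)-2-[4-(benzyloxy)phenyl]-4-[2,4,6-tris(benzyloxy)phenyl]-2H-chromene | C1(c2c(OCc3ccccc3)cc(OCc3ccccc3)cc2OCc2ccccc2)=C[C@@H](c2ccc(OCc3ccccc3)cc2)Oc2cc(OCc3ccccc3)ccc21 | intermediate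
9 | (2S,4S)-7-(benzyloxy)-2-[4-(benzyloxy)phenyl]-4-[2,4,6-tris(benzyloxy)phenyl]chromane (formed in the flask) | C(c1ccccc1)Oc1cc(OCc2ccccc2)c([C@H]2C[C@@H](c3ccc(OCc4ccccc4)cc3)Oc3cc(OCc4ccccc4)ccc32)c(OCc2ccccc2)c1 | intermediate
10 | 2-[(2S,4S)-7-hydroxy-2-(4-hydroxyphenyl)chroman-4-yl]benzene-1,3,5-triol | Oc1cc(O)c([C@H]2C[C@@H](c3ccc(O)cc3)Oc3cc(O)ccc32)c(O)c1 | intermediate
11 | N,N-dimethyl-1-{2,4,6-trihydroxy-3-[(2S,4S)-7-hydroxy-2-(4-hydroxyphenyl)chroman-4-yl]phenyl}methaniminium chloride (formed in the flask) | C[N+](C)=Cc1c(O)cc(O)c([C@H]2C[C@@H](c3ccc(O)cc3)Oc3cc(O)ccc32)c1O.[Cl-] | intermediate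
12 | 2,4,6-trihydroxy-3-[(2S,4S)-7-hydroxy-2-(4-hydroxyphenyl)chroman-4-yl]benzaldehyde | O=Cc1c(O)cc(O)c([C@H]2C[C@@H](c3ccc(O)cc3)Oc3cc(O)ccc32)c1O | intermediate
13 | 1-undecene | C=CCCCCCCCCC | starting material
14 | 1-{2,4,6-trihydroxy-3-[(2S,4S)-7-hydroxy-2-(4-hydroxyphenyl)chroman-4-yl]phenyl}dodecan-1-one | CCCCCCCCCCCC(=O)c1c(O)cc(O)c([C@H]2C[C@@H](c3ccc(O)cc3)Oc3cc(O)ccc32)c1O | target

**Step count and risks**
Total step count: 7. Longest linear sequence: 6 (steps 1, 2, 4, 5, 6, 7).

Steps most likely to fail:

Step 7. The hydroacylation may fail through binding of the catalyst by the other phenoxides or low solubility of the pentaphenol. It may also fail through decarbonylation of the crowded acyl rhodium hydride, or through isomerisation of 1-undecene to internal alkenes that do not react. The fallback makes the same bond by carbonyl addition instead of C–H activation and sets out from 12. Exhaustive O-benzylation (BnBr, K2CO3, DMF, 50 °C) should give 2,4,6-tris(benzyloxy)-3-[(2S,4S)-7-(benzyloxy)-2-[4-(benzyloxy)phenyl]chroman-4-yl]benzaldehyde F1. Addition of C11H23MgBr (undecylmagnesium bromide, THF, 0 °C) should give 1-{2,4,6-tris(benzyloxy)-3-[(2S,4S)-7-(benzyloxy)-2-[4-(benzyloxy)phenyl]chroman-4-yl]phenyl}dodecan-1-ol F2 as a mixture of carbinol epimers, which does not matter. Dess–Martin oxidation (CH2Cl2, rt) should give 1-{2,4,6-tris(benzyloxy)-3-[(2S,4S)-7-(benzyloxy)-2-[4-(benzyloxy)phenyl]chroman-4-yl]phenyl}dodecan-1-one F3. Hydrogenolysis (H2, Pd/C, EtOAc/MeOH, rt) removes the five benzyl groups and comes back to the route at 14.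

Step 5. Saturation may stall at the hindered trisubstituted alkene, the allylic and benzylic C2–O bond may be opened by hydrogenolysis before the alkene is reduced, or facial selectivity may erode. The fallback replaces surface hydrogenation by ionic hydrogenation and sets out from 8. With Et3SiH and CF3CO2H in CH2Cl2 at -20 °C, protonation at C3 gives the C4 cation stabilised by rings A and D, and hydride is delivered pseudoaxially, trans to the C2 aryl group. This should give the 2,4-cis compound 9, now isolated and purified. Separate hydrogenolysis (H2, Pd(OH)2/C, EtOAc/MeOH, rt) then comes back to the route at 10. No new compound arises.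

Step 4. Transmetalation or reductive elimination may be slow with the doubly ortho-substituted arylzinc, the organozinc may be protonated, or the chromene product may ring-open on heating. The fallback forms the C4–aryl bond by carbonyl addition instead of cross-coupling and sets out from ketone 2 and aryllithium 6 (generated from 5 as in step 4). Transmetalation of 6 with anhydrous CeCl3 (THF, -78 °C) gives dichloro[2,4,6-tris(benzyloxy)phenyl]cerium F4, whose low basicity should suppress enolisation and ring opening of the flavanone. Its 1,2-addition to 2 gives (2S)-7-(benzyloxy)-2-[4-(benzyloxy)phenyl]-4-[2,4,6-tris(benzyloxy)phenyl]chroman-4-ol F5 as a mixture of C4 epimers, which does not matter. Ionic deoxygenation (Et3SiH, CF3CO2H, CH2Cl2, -20 °C) through the same C4 cation as above should give isolated 9, where the fallback comes back to the route. Compound 9 is carried to 10 by the hydrogenolysis half of step 5.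

**Further compounds**
F1 | step 7 | 2,4,6-tris(benzyloxy)-3-[(2S,4S)-7-(benzyloxy)-2-[4-(benzyloxy)phenyl]chroman-4-yl]benzaldehyde | O=Cc1c(OCc2ccccc2)cc(OCc2ccccc2)c([C@H]2C[C@@H](c3ccc(OCc4ccccc4)cc3)Oc3cc(OCc4ccccc4)ccc32)c1OCc1ccccc1
F2 | step 7 | 1-{2,4,6-tris(benzyloxy)-3-[(2S,4S)-7-(benzyloxy)-2-[4-(benzyloxy)phenyl]chroman-4-yl]phenyl}dodecan-1-ol (carbinol epimers) | CCCCCCCCCCCC(O)c1c(OCc2ccccc2)cc(OCc2ccccc2)c([C@H]2C[C@@H](c3ccc(OCc4ccccc4)cc3)Oc3cc(OCc4ccccc4)ccc32)c1OCc1ccccc1
F3 | step 7 | 1-{2,4,6-tris(benzyloxy)-3-[(2S,4S)-7-(benzyloxy)-2-[4-(benzyloxy)phenyl]chroman-4-yl]phenyl}dodecan-1-one | CCCCCCCCCCCC(=O)c1c(OCc2ccccc2)cc(OCc2ccccc2)c([C@H]2C[C@@H](c3ccc(OCc4ccccc4)cc3)Oc3cc(OCc4ccccc4)ccc32)c1OCc1ccccc1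
F0 | step 5 | none | none
F4 | step 4 | dichloro[2,4,6-tris(benzyloxy)phenyl]cerium | Cl[Ce](Cl)c1c(OCc2ccccc2)cc(OCc2ccccc2)cc1OCc1ccccc1
F5 | step 4 | (2S)-7-(benzyloxy)-2-[4-(benzyloxy)phenyl]-4-[2,4,6-tris(benzyloxy)phenyl]chroman-4-ol (C4 epimers) | OC1(c2c(OCc3ccccc3)cc(OCc3ccccc3)cc2OCc2ccccc2)C[C@@H](c2ccc(OCc3ccccc3)cc2)Oc2cc(OCc3ccccc3)ccc21
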